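A direct plan would add the lithium enolate of the ring B methyl ketone A2 to a hexasubstituted ring A aldehyde A1 (four steps from 5-bromoresorcinol, with bromine and iodine as mere placeholders), silylate the aldol A3, reduce the ketone with a CBS catalyst to the (1S)-bromo alcohol A4, close ring C by palladium-catalysed C–O coupling to the flavan A5, and then desilylate, oxidise C4 and remove the MOM groups. Its weakest steps would be:
(1) the aldol addition, which would create a C4 carbinol centre the target lacks, so that silylation, desilylation and oxidation would only hide and then erase it while every intermediate is carried as an epimer pair;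
(2) the CBS reduction, the sole source of the C2 configuration, which would have to tell an aryl group from a branched CH2CH(OSi)Ar chain on an epimer mixture whose enantiomeric purity is hard to assay;
(3) the C–O ring closure, which would be run on the most precious material at a bromide flanked on both sides, with a secondary benzylic alkoxide on palladium that is prone to β-hydride elimination.

**Plan of the new route.** The retrosynthesis cuts C2–C1' (ring B from ring C) and C8–CH2 (prenyl from ring A). Rings A and C are present from the first step as a chromone. The prenyl group is carried from O5 to C8 by a europium-templated para-Claisen–Cope shift, possible because C8 is para to O5 and O5 forms a chelate with the C4 carbonyl. Ring B is joined last by a rhodium-catalysed enantioselective 1,4-addition of its boronic acid to the C2=C3–C4=O unit of ring C. This works because C2, the only stereocentre, is the β-carbon of that unit and holds ring B by a single C–C bond. C4 stays a ketone throughout, C2 is set by the catalyst on a flat achiral substrate in the bond-forming step, and no ring is closed on late material, so the carbinol detour, the reduction of an epimer mixture and the C–O coupling do not arise.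

Key step: step 7

Remark: 5,7-dihydroxychromone (1) is taken as a purchasable starting material.
Remark: the facial sense of the rhodium/diene arylation is taken from the model for cyclic enones ((S,S)-diene gives 2S); if it proved opposite, the (R,R)-diene would be used with no other change.

Step 1
Reactants: 1 5,7-dihydroxychromone
Product: 2 5-hydroxy-4-oxo-4H-chromen-7-yl acetate
Conditions: Ac2O (1.1 equiv), pyridine, 0 °C → rt
Reagents that add atoms: acetic anhydride, CC(=O)OC(C)=O
Why: O-Acylation should take place only at the free, acidic 7-hydroxyl, because the 5-hydroxyl is held in a hydrogen bond to the C4 carbonyl, as in the 7-monoacylation of 5,7-dihydroxyflavonoids.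

Step 2
Reactants: 2 5-hydroxy-4-oxo-4H-chromen-7-yl acetate; 3 prenol (3-methylbut-2-en-1-ol)
Product: 4 5-[(3-methylbut-2-en-1-yl)oxy]-4-oxo-4H-chromen-7-yl acetate
Conditions: PPh3 (1.5 equiv), DIAD (1.5 equiv), THF, 0 °C → rt
Reagents that add atoms: none
Why: Mitsunobu etherification alkylates the chelated 5-hydroxyl at the primary carbon of prenol under neutral conditions that leave the aryl acetate in place, where basic alkylation would scramble it.

Step 3
Reactants: 4 5-[(3-methylbut-2-en-1-yl)oxy]-4-oxo-4H-chromen-7-yl acetate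
Product: 7 5-hydroxy-8-(3-methylbut-2-en-1-yl)-4-oxo-4H-chromen-7-yl acetate, via ortho-dienone 5 (not isolated), via para-dienone 6 (not isolated)
Conditions: Eu(fod)3 (10 mol %; fod = 6,6,7,7,8,8,8-heptafluoro-2,2-dimethyloctane-3,5-dionate), acid-free CHCl3, 60 °C, sealed tube
Reagents that add atoms: none
Why: Trivalent europium chelated between the C4 carbonyl and O5 accelerates the aromatic Claisen [3,3] shift to C6, the only free ortho position, and the crowded ortho-dienone passes the side chain on by a Cope [3,3] shift to C8, para to O5, where enolisation gives the phenol with a linear prenyl group (para-Claisen–Cope rearrangement, as with 5-prenyloxyflavonoids); the step is placed before C2 exists so that Lewis acid and heat cannot touch the stereocentre.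

Step 4
Reactants: 7 5-hydroxy-8-(3-methylbut-2-en-1-yl)-4-oxo-4H-chromen-7-yl acetate
Product: 8 8-(3-methylbut-2-en-1-yl)-4-oxo-4H-chromene-5,7-diyl diacetate
Conditions: Ac2O (3 equiv), Et3N (4 equiv), DMAP (10 mol %), CH2Cl2, rt
Reagents that add atoms: acetic anhydride, CC(=O)OC(C)=O
Why: DMAP-catalysed acylation caps the chelated 5-hydroxyl, which would otherwise bind rhodium as a β-ketophenolate in the key step, and the second acetoxy group makes C2 more electrophilic.

Step 5
Reactants: 9 4-bromo-2-iodoanisole; 10 prenyl bromide (1-bromo-3-methylbut-2-ene)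
Product: 12 4-bromo-1-methoxy-2-(3-methylbut-2-en-1-yl)benzene, via arylmagnesium chloride 11 (not isolated)
Conditions: i-PrMgCl·LiCl (1.05 equiv), THF, −30 °C; then CuI (10 mol %), prenyl bromide (1.3 equiv), −30 → 0 °C
Reagents that add atoms: none
Why: Iodine–magnesium exchange is selective for C–I over C–Br, and copper-catalysed allylic substitution of prenyl bromide at its unhindered CH2 end should give the linear prenyl arene with the bromide kept for the next step.

Step 6
Reactants: 12 4-bromo-1-methoxy-2-(3-methylbut-2-en-1-yl)benzene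
Product: 15 [4-methoxy-3-(3-methylbut-2-en-1-yl)phenyl]boronic acid, via aryllithium 13 (not isolated), via lithium triisopropoxyborate 14 (not isolated)
Conditions: n-BuLi (1.05 equiv), THF, −78 °C; B(Oi-Pr)3 (1.5 equiv), −78 °C → rt; 1 M aq. HCl, 0 °C, brief
Reagents that add atoms: triisopropyl borate, CC(C)OB(OC(C)C)OC(C)C; water, O
Why: Bromine–lithium exchange and trapping of the aryllithium with the borate ester give the ate complex, which brief cold aqueous acid hydrolyses to the boronic acid without touching the prenyl alkene.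

Step 7
Reactants: 8 8-(3-methylbut-2-en-1-yl)-4-oxo-4H-chromene-5,7-diyl diacetate; 15 [4-methoxy-3-(3-methylbut-2-en-1-yl)phenyl]boronic acid
Product: 16 (2S)-2-[4-methoxy-3-(3-methylbut-2-en-1-yl)phenyl]-8-(3-methylbut-2-en-1-yl)-4-oxochromane-5,7-diyl diacetate
Conditions: [RhCl(C2H4)2]2 (2.5 mol %), (1S,4S)-2,5-diphenylbicyclo[2.2.2]octa-2,5-diene (5.5 mol %), 15 (2.5 equiv), KOH (10 mol %), 1,4-dioxane/H2O (10:1), 40 °C
Reagents that add atoms: none
Why: The hydroxo-rhodium(diene) complex transmetalates with the boronic acid to an aryl–rhodium species, the C2=C3 bond of the chromone coordinates and inserts into the Rh–aryl bond with the aryl group going to C2, and water protonates the resulting oxa-π-allyl rhodium enolate at C3, which returns the hydroxo complex and leaves C4 as the ketone. The closest known reaction type is the Hayashi–Miyaura asymmetric 1,4-addition of arylboronic acids to chromones with rhodium–chiral diene catalysts, which gives 2-arylchroman-4-ones. No ring is closed: ring B is attached to the finished A/C bicycle through the new C2–C1' bond. The C2 centre is set by the twofold-symmetric diene, which leaves one enantioface of the flat C2=C3 bond open to the aryl group, and the (S,S)-diene should give 2S by the model for cyclic enones. The step needs 1,4- over 1,2-addition, inert prenyl alkenes and aryl acetates, and no base-induced opening of the product to the chalcone. These should be secured by the vinylogous-ester C4 carbonyl shielded by the 5-acetoxy group, by the electron-rich trisubstituted alkenes that cannot compete with the electron-poor C2=C3 bond for insertion, and by the nearly neutral medium buffered by the excess boronic acid.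

Step 8
Reactants: 16 (2S)-2-[4-methoxy-3-(3-methylbut-2-en-1-yl)phenyl]-8-(3-methylbut-2-en-1-yl)-4-oxochromane-5,7-diyl diacetate
Product: 17 (2S)-5,7-dihydroxy-2-[4-methoxy-3-(3-methylbut-2-en-1-yl)phenyl]-8-(3-methylbut-2-en-1-yl)chroman-4-one (target)
Conditions: K2CO3 (2.5 equiv), MeOH, 0 °C, short reaction time; then 1 M aq. HCl to pH 5
Reagents that add atoms: none
Why: Methanolysis of the two aryl acetates is fast at 0 °C, and C2 should hold because opening of ring C would need C3 deprotonation and loss of the O1 phenoxide, both disfavoured once the ring A phenoxides are formed, while the 4'-methoxy group rules out a quinone methide pathway.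

**Compound list**

1 | 5,7-dihydroxychromone (5,7-dihydroxy-4H-chromen-4-one) | O=c1ccoc2cc(O)cc(O)c12 | starting material
2 | 5-hydroxy-4-oxo-4H-chromen-7-yl acetate | CC(=O)Oc1cc(O)c2c(c1)occc2=O | intermediate
3 | prenol (3-methylbut-2-en-1-ol) | CC(C)=CCO | starting material
4 | 5-[(3-methylbut-2-en-1-yl)oxy]-4-oxo-4H-chromen-7-yl acetate | CC(=O)Oc1cc(OCC=C(C)C)c2c(c1)occc2=O | intermediate
5 | ortho-dienone, racemic 6-(2-methylbut-3-en-2-yl)-4,5-dioxo-5,6-dihydro-4H-chromen-7-yl acetate (not isolated) | CC(=O)OC1=CC2=C(C(=O)C=CO2)C(=O)C1C(C)(C)C=C | intermediate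
6 | para-dienone, racemic 8-(3-methylbut-2-en-1-yl)-4,5-dioxo-5,8-dihydro-4H-chromen-7-yl acetate (not isolated) | CC(=O)OC1=CC(=O)C2=C(OC=CC2=O)C1CC=C(C)C | intermediate
7 | 5-hydroxy-8-(3-methylbut-2-en-1-yl)-4-oxo-4H-chromen-7-yl acetate | CC(=O)Oc1cc(O)c2c(c1CC=C(C)C)occc2=O | intermediate
8 | 8-(3-methylbut-2-en-1-yl)-4-oxo-4H-chromene-5,7-diyl diacetate | CC(=O)Oc1cc(OC(C)=O)c2c(c1CC=C(C)C)occc2=O | intermediate
9 | 4-bromo-2-iodoanisole (4-bromo-2-iodo-1-methoxybenzene) | COc1ccc(Br)cc1I | starting material
10 | prenyl bromide (1-bromo-3-methylbut-2-ene) | CC(C)=CCBr | starting material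
11 | (5-bromo-2-methoxyphenyl)magnesium chloride (not isolated) | COc1ccc(Br)cc1[Mg]Cl | intermediate
12 | 4-bromo-1-methoxy-2-(3-methylbut-2-en-1-yl)benzene | COc1ccc(Br)cc1CC=C(C)C | intermediate
13 | [4-methoxy-3-(3-methylbut-2-en-1-yl)phenyl]lithium (not isolated) | COc1ccc([Li])cc1CC=C(C)C | intermediate
14 | lithium triisopropoxy[4-methoxy-3-(3-methylbut-2-en-1-yl)phenyl]borate (not isolated) | COc1ccc([B-](OC(C)C)(OC(C)C)OC(C)C)cc1CC=C(C)C.[Li+] | intermediate
15 | [4-methoxy-3-(3-methylbut-2-en-1-yl)phenyl]boronic acid | COc1ccc(B(O)O)cc1CC=C(C)C | intermediate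
16 | (2S)-2-[4-methoxy-3-(3-methylbut-2-en-1-yl)phenyl]-8-(3-methylbut-2-en-1-yl)-4-oxochromane-5,7-diyl diacetate | COc1ccc([C@@H]2CC(=O)c3c(OC(C)=O)cc(OC(C)=O)c(CC=C(C)C)c3O2)cc1CC=C(C)C | intermediate
17 | (2S)-5,7-dihydroxy-2-[4-methoxy-3-(3-methylbut-2-en-1-yl)phenyl]-8-(3-methylbut-2-en-1-yl)chroman-4-one | COc1ccc([C@@H]2CC(=O)c3c(O)cc(O)c(CC=C(C)C)c3O2)cc1CC=C(C)C | target

**Step count and risks**

Total steps: 8. Longest linear sequence: 6 (steps 1, 2, 3, 4, 7, 8); steps 5 and 6 form the ring B branch.

Steps most likely to fail: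

1. Step 7. Turnover may stall through protodeboronation of the electron-rich boronic acid or through loss of an acetate to a deactivating phenoxide, or the facial selectivity may be insufficient. Fallback, setting out from 8 and 15: the arylation would be run without asymmetric induction with the achiral catalyst [Rh(OH)(cod)]2 (cod = cycloocta-1,5-diene) in dioxane/H2O to give the racemic flavanone diacetate F1. This would be resolved kinetically by asymmetric transfer hydrogenation with [RhCl(C5Me5)((R,R)-TsDPEN)] (TsDPEN = N-tosyl-1,2-diphenylethane-1,2-diamine) and HCO2H/Et3N in EtOAc. The catalyst enantiomer would be the one that reduces the (2R)-ketone faster, expected to be (R,R), giving the cis-(2R,4R)-flavan-4-ol F2. The unreduced (2S)-ketone would be separated by chromatography and rejoins the route at 16, at the cost of at most half of the material.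

2. Step 3. The rearrangement may stop after the first [3,3] shift, with enolisation of the ortho-dienone to the 6-(2-methylbut-3-en-2-yl) isomer, or the acetate may be lost on the Lewis acid. Fallback, setting out from 1: the C8 side chain would be brought in from O7 instead. O-Allylation of the 7-hydroxyl (allyl bromide, K2CO3, acetone) would give 7-(allyloxy)-5-hydroxychromone F3. Thermal ortho-Claisen rearrangement (N,N-diethylaniline, 190 °C), expected mainly at C8, would give 8-allyl-5,7-dihydroxychromone F4. Diacetylation (Ac2O, pyridine, DMAP) would give the 8-allyl diacetate F5. Olefin cross-metathesis with 2-methylbut-2-ene (second-generation Grubbs catalyst [RuCl2(=CHPh)(H2IMes)(PCy3)], CH2Cl2, 40 °C) would turn allyl into prenyl and rejoin the route at 8.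

3. Step 8. Configuration at C2 may be partly lost through base-induced opening of ring C to the chalcone and reclosure. Fallback, setting out from 7: the acyl groups would be exchanged for silyl groups before the stereocentre exists. Methanolysis (K2CO3, MeOH) would give 5,7-dihydroxy-8-(3-methylbut-2-en-1-yl)chromone F6. Silylation (t-BuMe2SiOTf, 2,6-lutidine, CH2Cl2) would give the bis-silyl ether F7. The same rhodium-catalysed arylation with 15 would give the (2S)-bis-silyl flavanone F8. Desilylation with Et3N·3HF in THF at 0 °C, a weakly acidic fluoride source, would reach 17 directly.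

**Further compounds**

F1 | step 7 | racemic 2-[4-methoxy-3-(3-methylbut-2-en-1-yl)phenyl]-8-(3-methylbut-2-en-1-yl)-4-oxochromane-5,7-diyl diacetate | COc1ccc(C2CC(=O)c3c(OC(C)=O)cc(OC(C)=O)c(CC=C(C)C)c3O2)cc1CC=C(C)C
F2 | step 7 | (2R,4R)-4-hydroxy-2-[4-methoxy-3-(3-methylbut-2-en-1-yl)phenyl]-8-(3-methylbut-2-en-1-yl)chromane-5,7-diyl diacetate | COc1ccc([C@H]2C[C@@H](O)c3c(OC(C)=O)cc(OC(C)=O)c(CC=C(C)C)c3O2)cc1CC=C(C)C
F3 | step 3 | 7-(allyloxy)-5-hydroxychromone (5-hydroxy-7-(prop-2-en-1-yloxy)-4H-chromen-4-one) | C=CCOc1cc(O)c2c(c1)occc2=O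
F4 | step 3 | 8-allyl-5,7-dihydroxychromone (5,7-dihydroxy-8-(prop-2-en-1-yl)-4H-chromen-4-one) | C=CCc1c(O)cc(O)c2c1occc2=O
F5 | step 3 | 4-oxo-8-(prop-2-en-1-yl)-4H-chromene-5,7-diyl diacetate | C=CCc1c(OC(C)=O)cc(OC(C)=O)c2c1occc2=O
F6 | step 8 | 5,7-dihydroxy-8-(3-methylbut-2-en-1-yl)-4H-chromen-4-one | CC(C)=CCc1c(O)cc(O)c2c1occc2=O
F7 | step 8 | 5,7-bis(tert-butyldimethylsilyloxy)-8-(3-methylbut-2-en-1-yl)-4H-chromen-4-one | CC(C)=CCc1c(O[Si](C)(C)C(C)(C)C)cc(O[Si](C)(C)C(C)(C)C)c2c1occc2=O
F8 | step 8 | (2S)-5,7-bis(tert-butyldimethylsilyloxy)-2-[4-methoxy-3-(3-methylbut-2-en-1-yl)phenyl]-8-(3-methylbut-2-en-1-yl)chroman-4-one | COc1ccc([C@@H]2CC(=O)c3c(O[Si](C)(C)C(C)(C)C)cc(O[Si](C)(C)C(C)(C)C)c(CC=C(C)C)c3O2)cc1CC=C(C)C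
A1 | direct plan | 2-bromo-4,6-bis(methoxymethoxy)-3-(3-methylbut-2-en-1-yl)benzaldehyde | COCOc1cc(OCOC)c(CC=C(C)C)c(Br)c1C=O
A2 | direct plan | 1-[4-methoxy-3-(3-methylbut-2-en-1-yl)phenyl]ethan-1-one | COc1ccc(C(C)=O)cc1CC=C(C)C
A3 | direct plan | racemic 3-[2-bromo-4,6-bis(methoxymethoxy)-3-(3-methylbut-2-en-1-yl)phenyl]-3-hydroxy-1-[4-methoxy-3-(3-methylbut-2-en-1-yl)phenyl]propan-1-one | COc1ccc(C(=O)CC(O)c2c(OCOC)cc(OCOC)c(CC=C(C)C)c2Br)cc1CC=C(C)C
A4 | direct plan | (1S)-3-[2-bromo-4,6-bis(methoxymethoxy)-3-(3-methylbut-2-en-1-yl)phenyl]-3-(tert-butyldimethylsilyloxy)-1-[4-methoxy-3-(3-methylbut-2-en-1-yl)phenyl]propan-1-ol, both epimers at C3 | COc1ccc([C@@H](O)CC(O[Si](C)(C)C(C)(C)C)c2c(OCOC)cc(OCOC)c(CC=C(C)C)c2Br)cc1CC=C(C)C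
A5 | direct plan | (2S)-4-(tert-butyldimethylsilyloxy)-5,7-bis(methoxymethoxy)-4'-methoxy-8,3'-bis(3-methylbut-2-en-1-yl)flavan, both epimers at C4 | COc1ccc([C@@H]2CC(O[Si](C)(C)C(C)(C)C)c3c(OCOC)cc(OCOC)c(CC=C(C)C)c3O2)cc1CC=C(C)C
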